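## The problem

The target is a trans-fused tetrahydroindene: a cyclopentene (ring A: C1, C2, C3, C3a, C7a) fused to a cyclohexene (ring B: C3a, C4, C5, C6, C7, C7a). It has five stereocentres, four of them contiguous on ring B, and C6 and C7 are adjacent quaternary carbons. Ring B carries the C4 methyl on the C4=C5 alkene, C6 with ethyl and an (E,E)-2-methyl-4-phenylbutadienyl chain, and C7 with methyl and a neopentyl-type carboxylic acid. The control relations that can be used are these: a tertiary ester-bearing C7 can steer alkylation at C6 and additions at C7a and C3a; a quaternary C6 can then fix C7 through a cis-fused lactone; C3a fixes C7a thermodynamically once C7a is alpha to a carbonyl; and C3 can be left to the last ring closure. The styryl diene will not tolerate strong acid, electrophilic oxidants or hydrogenation, and the skipped C4=C5 alkene must not migrate. The C7 acid is too hindered to be released by saponification, so it needs an ester that falls off under neutral conditions. The enabling feature is that ring A is a cyclopentene whose C1=C2 bond lies between the ethyl-bearing C1 and the methyl-bearing C3, so cutting C1=C2 and C2–C3 leaves only a propanoyl group on C7a and an ethyl group on C3a, joined by a one-carbon insertion.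

## Retrosynthesis

Acid 29 is traced to its allyl ester 28 by cutting the ester C–O bond. The allyl group is chosen because zerovalent palladium removes it without acid, base or fluoride, none of which the diene and the hindered carboxyl welcome together.

Ester 28 is cut at C2–C3 and C1=C2 to ethyl ketone 24 and (trimethylsilyl)diazomethane 25, whose carbon becomes C2. Against an aldol or metathesis closure of ring A, this cut needs no functional group on the C3a side chain and no C3 stereocentre carried through the route. The precursor is monocyclic with four stereocentres. The forward step must choose the C3 methylene over other C–H bonds and pick one of its two hydrogens.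

Ketone 24 is cut at the C1–ethyl bond to aldehyde 22, and 22 is traced to dimethyl acetal 20. Carrying the C7a acyl carbon as an acetal keeps an enolisable carbonyl away from the enolate, ylide and phosphonate steps. Its unmasking is also the point where C7a is equilibrated trans to the C3a ethyl group.

Diene 20 is cut at both alkenes of the side chain to aldehyde 16, ylide 17 and phosphonate 19, by way of enal 18. Two E-selective olefinations are simpler than any single reagent carrying the whole chain. The forward reaction is asked to olefinate a neopentyl aldehyde.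

Aldehyde 16 is traced through hydroxy ester 15 and carboxylate 14 to lactone 13. The lactone holds the C6 carbinol carbon and the C7 carboxyl carbon in one ring, and opening it tells them apart: one becomes the aldehyde, the other the allyl ester.

Lactone 13 is cut at the C7–methyl bond to lactone 12, which comes from silyl ether ester 11 by desilylation and ring closure. Methylating an open-chain C7 ester would rest on a small facial bias between two crowded faces. An enolate at the ring fusion of a five-membered lactone alkylates to the cis-fused product, which ties C7 to C6.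

Ester 11 is traced to enol triflate 10 (C5–O reduced to C5–H) and 10 to enone 9 by cutting the C3a–ethyl bond. One conjugate addition sets C3a, and trapping its enolate places the C4=C5 alkene without any regiochemical choice. The addition must occur axially, trans to the C7 ester.

Enone 9 is cut at the C7a–CH(OMe)2 bond to dienol silyl ether 8, made from hydroxy ketone 7. The gamma position of the enone is the only handle on C7a, and a vinylogous Mukaiyama reaction uses it directly.

Hydroxy ketone 7 is cut at C6–CH2OH to enone 6, and 6 at C6–ethyl to enone 5. The order matters: the second electrophile enters anti to the C7 ester, so ethyl goes in first and the one-carbon unit second.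

Enone 5 is cut at C6–C7 (Michael addition) and C3a=C4 (aldol condensation) to keto ester 1 and enal 2. An aminocatalyst sets C7, the only stereocentre that comes from a reagent. C7 acts as a relay: it directs C6, C7a and C3a and is itself overwritten when 13 is made.

## Roads not taken

Alternative 1: Ring B would be annulated onto a preformed ring A by cutting C7–C7a and C5=C6. The enolate of an alpha-methyl beta-keto ester would add to C7a of a chiral acetylcyclopentene, and the acetyl methyl would then condense on the ethyl ketone to give bicyclic enone A1. This is convergent: C3 comes from a small chiral cyclopentene, and C7, C7a and C3a are set in one operation, so the bicyclic core is reached in fewer steps than ring B is reached here. The weak points are the Michael addition of a fully substituted enolate to a beta,beta-disubstituted enone, which is slow and reversible, and the choice between methyl and ester faces at C7, which only remote ring A substituents can bias. C3a is alpha to the C4 ketone in A1 and can slip to the more stable cis-fused hydrindanone. C6 would still have to be made quaternary by conjugate addition next to quaternary C7, and the C1 oxygen would still have to become ethyl and an alkene. The chosen plan is longer, but it sets C6 by enolate alkylation under a strong neighbouring bias before C7 is made quaternary.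

Alternative 2: The cut is C1–C7a and C6–C7. An alkenylcopper reagent would add to C7a of an unsaturated delta-lactone, and the trapped silyl ketene acetal would undergo a ring-contracting Claisen rearrangement through a boat to give ring B acid A2. This is the most step-economical way to make the C6–C7 bond. It forms both quaternary centres with chirality transfer from the C4 carbinol and delivers the free acid, and in that respect it is better than the chosen plan. Against it, the lactone substrate needs a geometrically pure trisubstituted alkene, a tertiary allylic carbinol and the C3 stereocentre in an acyclic side chain, all made beforehand. The rearrangement must form two adjacent quaternary carbons through an enforced boat, where elimination of the allylic carboxylate competes. Ring A would then be closed by metathesis with a second-generation ruthenium catalyst. The chosen plan sets against this that every stereocentre is set on a conformationally defined ring by a textbook type of control, and that ring A needs no prefunctionalised side chain.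

Alternative 3: The cut is C1–C2 together with the C3–H bond. A C7a aldehyde would add across a C3a isopropenyl group under catalysis by monovalent rhodium to give trans-fused ketone A3. The step is catalytic and atom-economical, avoids diazo and organolithium reagents, and uses an aldehyde that is less hindered than ketone 24; these are real advantages. For this target the aldehyde sits next to quaternary C7, so decarbonylation competes, and 1,1-disubstituted alkenes insert slowly. A3 is still two steps from ring A: the C1 ketone must be turned into an enol triflate toward C2 without epimerising C7a and then coupled with an ethyl nucleophile. The diene would also have to be built after ring closure, which lengthens the end. The chosen insertion delivers the ethyl group and the C1=C2 alkene in one step with the diene already in place, at the price of a stoichiometric high-energy intermediate.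

Key step: step 17

Assumption: atom labels C1 to C7a are those of the hydrindene core with the carboxyl carbon on C7. They are kept for the monocyclic intermediates, whose systematic names use their own locants.

## Route

Step 1
Reactants: 1 tert-butyl 3-oxopentanoate; 2 ethyl (2E)-4-oxobut-2-enoate
Product: 5 ethyl (1S)-4-methyl-5-oxocyclohex-3-ene-1-carboxylate, via Michael adduct 3 (not isolated), via cyclohexenone diester 4 (not isolated)
Conditions: (R)-2-[diphenyl(trimethylsilyloxy)methyl]pyrrolidine (10 mol%), PhCO2H (10 mol%), toluene, rt; then p-TsOH·H2O, toluene, 80 °C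
Reagents that add atoms: none
Why: Iminium-catalysed Michael addition, then acid-mediated aldol condensation through the ethyl ketone CH2 and loss of isobutene and CO2 (organocatalytic Robinson-type annulation of beta-keto esters with enals). The aryl(silyloxy)methyl group of the (R)-catalyst screens one face of the E-iminium ion, so the keto ester should add to the other face and give the (S)-ester at C7.

Step 2
Reactants: 5 ethyl (1S)-4-methyl-5-oxocyclohex-3-ene-1-carboxylate
Product: 6 ethyl (1S,6R)-6-ethyl-4-methyl-5-oxocyclohex-3-ene-1-carboxylate (major epimer, used together with its C6 epimer)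
Conditions: LiN(iPr)2, THF, −78 °C; EtI, DMPU, −78 to −20 °C
Reagents that add atoms: iodoethane, CCI
Why: Kinetic alpha-prime deprotonation of the cross-conjugated enone and SN2 alkylation, as in carvone alkylations. The ester alpha-hydrogen at C7 is far less acidic and stays untouched, and the C6 epimer ratio does not matter because C6 is planarised again in step 3.

Step 3
Reactants: 6 ethyl (1S,6R)-6-ethyl-4-methyl-5-oxocyclohex-3-ene-1-carboxylate
Product: 7 ethyl (1S,6S)-6-ethyl-6-(hydroxymethyl)-4-methyl-5-oxocyclohex-3-ene-1-carboxylate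
Conditions: LiN(iPr)2, THF, −78 °C; CH2O (gas, from paraformaldehyde), −78 °C; AcOH quench at −78 °C
Reagents that add atoms: formaldehyde, C=O
Why: Aldol hydroxymethylation of the fully substituted lithium enolate. Allylic 1,2-strain with the C6 ethyl group turns the C7 ester axial, so formaldehyde should enter C6 on the opposite face (the rule for second alkylations of carvone), which puts CH2OH trans and ethyl cis to the ester and sets C6.

Step 4
Reactants: 7 ethyl (1S,6S)-6-ethyl-6-(hydroxymethyl)-4-methyl-5-oxocyclohex-3-ene-1-carboxylate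
Product: 8 ethyl (1S,6S)-5-[(tert-butyldimethylsilyl)oxy]-6-{[(tert-butyldimethylsilyl)oxy]methyl}-6-ethyl-4-methylcyclohexa-2,4-diene-1-carboxylate
Conditions: tBuMe2SiOTf (2.5 equiv), Et3N, CH2Cl2, 0 °C
Reagents that add atoms: tert-butyldimethylsilyl trifluoromethanesulfonate, CC(C)(C)[Si](C)(C)OS(=O)(=O)C(F)(F)F
Why: Soft enolisation: the silyl triflate and amine silylate the primary alcohol and convert the enone into its linear dienol silyl ether by gamma-deprotonation at C7a, the only site left once C6 is quaternary.

Step 5
Reactants: 8 ethyl (1S,6S)-5-[(tert-butyldimethylsilyl)oxy]-6-{[(tert-butyldimethylsilyl)oxy]methyl}-6-ethyl-4-methylcyclohexa-2,4-diene-1-carboxylate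
Product: 9 ethyl (1S,2R,6S)-6-{[(tert-butyldimethylsilyl)oxy]methyl}-2-(dimethoxymethyl)-6-ethyl-4-methyl-5-oxocyclohex-3-ene-1-carboxylate
Conditions: HC(OMe)3, Me3SiOTf (10 mol%), CH2Cl2, −78 °C
Reagents that add atoms: trimethyl orthoformate, COC(OC)OC
Why: Vinylogous Mukaiyama reaction: the dimethoxycarbenium ion attacks the gamma terminus C7a (the alpha carbon C4 is shielded by its methyl group) and the enone is regenerated. Attack anti to the vicinal C7 ester should give the trans acetal, which is also the all-equatorial isomer.

Step 6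
Reactants: 9 ethyl (1S,2R,6S)-6-{[(tert-butyldimethylsilyl)oxy]methyl}-2-(dimethoxymethyl)-6-ethyl-4-methyl-5-oxocyclohex-3-ene-1-carboxylate
Product: 10 ethyl (1S,2S,5S,6R)-2-{[(tert-butyldimethylsilyl)oxy]methyl}-6-(dimethoxymethyl)-2,5-diethyl-4-methyl-3-{[(trifluoromethyl)sulfonyl]oxy}cyclohex-3-ene-1-carboxylate
Conditions: Et2CuLi (from EtLi and CuI), Et2O, −78 °C; then Comins' reagent, THF, −78 to 0 °C
Reagents that add atoms: lithium diethylcuprate, [Li+].CC[Cu-]CC; Comins' reagent (N-(5-chloropyridin-2-yl)-1,1,1-trifluoro-N-[(trifluoromethyl)sulfonyl]methanesulfonamide), O=S(=O)(N(c1ccc(Cl)cn1)S(=O)(=O)C(F)(F)F)C(F)(F)F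
Why: Gilman conjugate addition followed by O-triflation of the regiodefined enolate. The half-chair is locked with the C7 ester and the C7a acetal equatorial (the flipped form has a 1,3-diaxial clash), and axial attack at C3a then brings ethyl in trans to the C7 ester, as in cuprate additions to carvone; this sets C3a.

Step 7
Reactants: 10 ethyl (1S,2S,5S,6R)-2-{[(tert-butyldimethylsilyl)oxy]methyl}-6-(dimethoxymethyl)-2,5-diethyl-4-methyl-3-{[(trifluoromethyl)sulfonyl]oxy}cyclohex-3-ene-1-carboxylate
Product: 11 ethyl (1S,2S,5S,6R)-2-{[(tert-butyldimethylsilyl)oxy]methyl}-6-(dimethoxymethyl)-2,5-diethyl-4-methylcyclohex-3-ene-1-carboxylate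
Conditions: Pd(OAc)2 (5 mol%), PPh3 (10 mol%), HCO2H, Bu3N, DMF, 60 °C
Reagents that add atoms: none
Why: Palladium-catalysed formate reduction of an enol triflate (oxidative addition, formate exchange, loss of CO2, reductive elimination). The C4=C5 alkene is left exactly where the enolate was, and no stereocentre is touched.

Step 8
Reactants: 11 ethyl (1S,2S,5S,6R)-2-{[(tert-butyldimethylsilyl)oxy]methyl}-6-(dimethoxymethyl)-2,5-diethyl-4-methylcyclohex-3-ene-1-carboxylate
Product: 12 (3aS,6S,7R,7aS)-7-(dimethoxymethyl)-3a,6-diethyl-5-methyl-3a,6,7,7a-tetrahydro-2-benzofuran-1(3H)-one (trans-fused lactone)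
Conditions: Bu4NF, THF, 0 to 40 °C
Reagents that add atoms: none
Why: Fluoride desilylation frees the alkoxide, which acylates on the neighbouring ethyl ester and closes the gamma-lactone. Any ring-fusion epimer formed under the basic conditions serves equally, because C7 is planarised in step 9.

Step 9
Reactants: 12 (3aS,6S,7R,7aS)-7-(dimethoxymethyl)-3a,6-diethyl-5-methyl-3a,6,7,7a-tetrahydro-2-benzofuran-1(3H)-one
Product: 13 (3aS,6S,7R,7aR)-7-(dimethoxymethyl)-3a,6-diethyl-5,7a-dimethyl-3a,6,7,7a-tetrahydro-2-benzofuran-1(3H)-one (cis-fused lactone)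
Conditions: LiN(iPr)2, THF, −78 °C; MeI, DMPU, −78 to −40 °C
Reagents that add atoms: iodomethane, CI
Why: Alkylation of a lactone enolate whose nucleophilic carbon is the ring-fusion atom of a bicyclo[4.3.0] system, which strongly favours the cis-fused product. Methyl therefore enters on the face of the C6 ethyl group and the carboxyl carbon ends on the face of the C6 CH2O group; this sets quaternary C7 and overwrites the relay centre.

Step 10
Reactants: 13 (3aS,6S,7R,7aR)-7-(dimethoxymethyl)-3a,6-diethyl-5,7a-dimethyl-3a,6,7,7a-tetrahydro-2-benzofuran-1(3H)-one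
Product: 15 prop-2-en-1-yl (1R,2S,5S,6R)-6-(dimethoxymethyl)-2,5-diethyl-2-(hydroxymethyl)-1,4-dimethylcyclohex-3-ene-1-carboxylate, via potassium carboxylate 14 (not isolated)
Conditions: KOH (1.05 equiv), MeOH/H2O, 65 °C; evaporate; CH2=CHCH2Br, DMF, 0 °C; used crude
Reagents that add atoms: potassium hydroxide, [K+].[OH-]; 3-bromoprop-1-ene, C=CCBr
Why: Saponification of the lactone and O-alkylation of the carboxylate salt under near-neutral conditions, a standard way to open gamma-lactones. The hydroxy ester is taken on at once so that it does not close again.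

Step 11
Reactants: 15 prop-2-en-1-yl (1R,2S,5S,6R)-6-(dimethoxymethyl)-2,5-diethyl-2-(hydroxymethyl)-1,4-dimethylcyclohex-3-ene-1-carboxylate
Product: 16 prop-2-en-1-yl (1R,2S,5S,6R)-6-(dimethoxymethyl)-2,5-diethyl-2-formyl-1,4-dimethylcyclohex-3-ene-1-carboxylate
Conditions: Dess–Martin periodinane, NaHCO3, CH2Cl2, 0 °C to rt
Reagents that add atoms: none
Why: Buffered Dess–Martin oxidation of the neopentyl alcohol to a non-enolisable aldehyde; it also removes the hydroxyl that could re-form the lactone.

Step 12
Reactants: 16 prop-2-en-1-yl (1R,2S,5S,6R)-6-(dimethoxymethyl)-2,5-diethyl-2-formyl-1,4-dimethylcyclohex-3-ene-1-carboxylate; 17 2-(triphenylphosphoranylidene)propanal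
Product: 18 prop-2-en-1-yl (1R,2R,5S,6R)-6-(dimethoxymethyl)-2,5-diethyl-1,4-dimethyl-2-[(1E)-2-methyl-3-oxoprop-1-en-1-yl]cyclohex-3-ene-1-carboxylate
Conditions: toluene, 110 °C
Reagents that add atoms: none
Why: Wittig reaction with a formyl-stabilised ylide, which should give the E-configured 2-methyl enal under thermodynamic control; the product enal is less electrophilic than 16 and should not react further.

Step 13
Reactants: 18 prop-2-en-1-yl (1R,2R,5S,6R)-6-(dimethoxymethyl)-2,5-diethyl-1,4-dimethyl-2-[(1E)-2-methyl-3-oxoprop-1-en-1-yl]cyclohex-3-ene-1-carboxylate; 19 diethyl benzylphosphonate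
Product: 20 prop-2-en-1-yl (1R,2S,5S,6R)-6-(dimethoxymethyl)-2,5-diethyl-1,4-dimethyl-2-[(1E,3E)-2-methyl-4-phenylbuta-1,3-dien-1-yl]cyclohex-3-ene-1-carboxylate
Conditions: NaH, THF, 0 °C to rt
Reagents that add atoms: none
Why: Horner–Wadsworth–Emmons olefination with a benzylphosphonate anion, which should give the E-styrene; the hindered allyl ester and the acetal are inert to the phosphonate anion.

Step 14
Reactants: 20 prop-2-en-1-yl (1R,2S,5S,6R)-6-(dimethoxymethyl)-2,5-diethyl-1,4-dimethyl-2-[(1E,3E)-2-methyl-4-phenylbuta-1,3-dien-1-yl]cyclohex-3-ene-1-carboxylate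
Product: 22 prop-2-en-1-yl (1R,2S,5S,6S)-2,5-diethyl-6-formyl-1,4-dimethyl-2-[(1E,3E)-2-methyl-4-phenylbuta-1,3-dien-1-yl]cyclohex-3-ene-1-carboxylate, via C7a-epimeric aldehyde 21 (not isolated)
Conditions: PPTS, acetone/H2O (10:1), 55 °C; then DBU (0.2 equiv), CH2Cl2, rt
Reagents that add atoms: water, O
Why: Mild acetal hydrolysis, then base equilibration of the aldehyde alpha-centre C7a. The isomer with formyl cis to the C3a ethyl group has a 1,3-diaxial contact in either half-chair, so the trans isomer required by the target should prevail; this sets C7a.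

Step 15
Reactants: 22 prop-2-en-1-yl (1R,2S,5S,6S)-2,5-diethyl-6-formyl-1,4-dimethyl-2-[(1E,3E)-2-methyl-4-phenylbuta-1,3-dien-1-yl]cyclohex-3-ene-1-carboxylate
Product: 23 prop-2-en-1-yl (1R,2S,5S,6S)-2,5-diethyl-6-(1-hydroxypropyl)-1,4-dimethyl-2-[(1E,3E)-2-methyl-4-phenylbuta-1,3-dien-1-yl]cyclohex-3-ene-1-carboxylate (both carbinol epimers)
Conditions: EtMgBr, THF, −78 °C; NH4Cl quench at −78 °C
Reagents that add atoms: ethylmagnesium bromide, CC[Mg]Br
Why: Grignard addition to the aldehyde, much faster than attack on the neopentyl allyl ester at low temperature; the carbinol configuration is erased in step 16.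

Step 16
Reactants: 23 prop-2-en-1-yl (1R,2S,5S,6S)-2,5-diethyl-6-(1-hydroxypropyl)-1,4-dimethyl-2-[(1E,3E)-2-methyl-4-phenylbuta-1,3-dien-1-yl]cyclohex-3-ene-1-carboxylate
Product: 24 prop-2-en-1-yl (1R,2S,5S,6S)-2,5-diethyl-1,4-dimethyl-2-[(1E,3E)-2-methyl-4-phenylbuta-1,3-dien-1-yl]-6-propanoylcyclohex-3-ene-1-carboxylate
Conditions: Dess–Martin periodinane, NaHCO3, CH2Cl2, rt
Reagents that add atoms: none
Why: Dess–Martin oxidation of the secondary alcohol to the ethyl ketone under buffered conditions that spare the diene; C7a is already at its thermodynamic configuration, so later enolisation cannot scramble it.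

Step 17
Reactants: 24 prop-2-en-1-yl (1R,2S,5S,6S)-2,5-diethyl-1,4-dimethyl-2-[(1E,3E)-2-methyl-4-phenylbuta-1,3-dien-1-yl]-6-propanoylcyclohex-3-ene-1-carboxylate; 25 (trimethylsilyl)diazomethane
Product: 28 prop-2-en-1-yl (3R,3aS,6S,7R,7aR)-1,6-diethyl-3,4,7-trimethyl-6-[(1E,3E)-2-methyl-4-phenylbuta-1,3-dien-1-yl]-3a,6,7,7a-tetrahydro-3H-indene-7-carboxylate, via lithium alkoxide adduct 26 (not isolated), via alkylidene carbene 27 (not isolated)
Conditions: 25, n-BuLi, THF, −78 °C; then 24, −78 to 0 °C
Reagents that add atoms: none
Why: Lithiated (trimethylsilyl)diazomethane adds to the C1 ketone of 24 to give alkoxide 26, which loses lithium trimethylsilanolate and then dinitrogen to give alkylidene carbene 27. The carbene carbon (C2) inserts into a C–H bond of the C3 methylene of the C3a ethyl group in a concerted 1,5-insertion with retention, the reaction type established for making cyclopentenes from dialkyl ketones. Ring A thus closes by insertion through a five-membered transition state, forming C2–C3 and leaving C1=C2 in place. The trans-diequatorial C7a alkylidene and C3a ethyl groups hold the C3 hydrogens within reach and give the trans ring fusion without touching C3a or C7a. C3 is set by the choice between the two diastereotopic hydrogens: the transition state that turns the C3 methyl away from C4 and its methyl group (cis to H-3a) avoids a 1,3 clash and should dominate. The step needs secondary C–H insertion to beat insertion into the C7 methyl group, 1,2-shift to an alkyne and addition to the diene; the intrinsic secondary-over-primary preference, the slow alkyl shift of dialkyl carbenes and the trans-1,3 placement of the dienyl chain secure this. Enolisation of the hindered ketone by the basic reagent is the main loss and only returns 24.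

Step 18
Reactants: 28 prop-2-en-1-yl (3R,3aS,6S,7R,7aR)-1,6-diethyl-3,4,7-trimethyl-6-[(1E,3E)-2-methyl-4-phenylbuta-1,3-dien-1-yl]-3a,6,7,7a-tetrahydro-3H-indene-7-carboxylate
Product: 29 (3R,3aS,6S,7R,7aR)-1,6-diethyl-3,4,7-trimethyl-6-[(1E,3E)-2-methyl-4-phenylbuta-1,3-dien-1-yl]-3a,6,7,7a-tetrahydro-3H-indene-7-carboxylic acid
Conditions: Pd(PPh3)4 (5 mol%), morpholine, THF, rt
Reagents that add atoms: none
Why: Allyl transfer from the ester to morpholine through a pi-allyl complex of zerovalent palladium (Tsuji–Trost deallylation) frees the hindered acid under neutral conditions that leave both ring alkenes and the diene alone.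

## Compound list

1 | tert-butyl 3-oxopentanoate | CCC(=O)CC(=O)OC(C)(C)C | starting material
2 | ethyl (2E)-4-oxobut-2-enoate | CCOC(=O)/C=C/C=O | starting material
3 | 1-tert-butyl 4-ethyl (3S)-3-(2-oxoethyl)-2-propanoylbutanedioate (C2 epimers) | O=CC[C@H](C(=O)OCC)C(C(=O)CC)C(=O)OC(C)(C)C | intermediate
4 | 2-tert-butyl 1-ethyl (1S)-4-methyl-3-oxocyclohex-4-ene-1,2-dicarboxylate (C2 epimers) | CC1=CC[C@H](C(=O)OCC)C(C(=O)OC(C)(C)C)C1=O | intermediate
5 | ethyl (1S)-4-methyl-5-oxocyclohex-3-ene-1-carboxylate | CC1=CC[C@H](C(=O)OCC)CC1=O | intermediate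
6 | ethyl (1S,6R)-6-ethyl-4-methyl-5-oxocyclohex-3-ene-1-carboxylate (major C6 epimer drawn) | CC1=CC[C@H](C(=O)OCC)[C@@H](CC)C1=O | intermediate
7 | ethyl (1S,6S)-6-ethyl-6-(hydroxymethyl)-4-methyl-5-oxocyclohex-3-ene-1-carboxylate | CC1=CC[C@H](C(=O)OCC)[C@@](CC)(CO)C1=O | intermediate
8 | ethyl (1S,6S)-5-[(tert-butyldimethylsilyl)oxy]-6-{[(tert-butyldimethylsilyl)oxy]methyl}-6-ethyl-4-methylcyclohexa-2,4-diene-1-carboxylate | CC1=C(O[Si](C)(C)C(C)(C)C)[C@](CC)(CO[Si](C)(C)C(C)(C)C)[C@@H](C(=O)OCC)C=C1 | intermediate
9 | ethyl (1S,2R,6S)-6-{[(tert-butyldimethylsilyl)oxy]methyl}-2-(dimethoxymethyl)-6-ethyl-4-methyl-5-oxocyclohex-3-ene-1-carboxylate | CC1=C[C@@H](C(OC)OC)[C@H](C(=O)OCC)[C@@](CC)(CO[Si](C)(C)C(C)(C)C)C1=O | intermediate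
10 | ethyl (1S,2S,5S,6R)-2-{[(tert-butyldimethylsilyl)oxy]methyl}-6-(dimethoxymethyl)-2,5-diethyl-4-methyl-3-{[(trifluoromethyl)sulfonyl]oxy}cyclohex-3-ene-1-carboxylate | CC1=C(OS(=O)(=O)C(F)(F)F)[C@](CC)(CO[Si](C)(C)C(C)(C)C)[C@@H](C(=O)OCC)[C@H](C(OC)OC)[C@@H]1CC | intermediate
11 | ethyl (1S,2S,5S,6R)-2-{[(tert-butyldimethylsilyl)oxy]methyl}-6-(dimethoxymethyl)-2,5-diethyl-4-methylcyclohex-3-ene-1-carboxylate | CC1=C[C@](CC)(CO[Si](C)(C)C(C)(C)C)[C@@H](C(=O)OCC)[C@H](C(OC)OC)[C@@H]1CC | intermediate
12 | (3aS,6S,7R,7aS)-7-(dimethoxymethyl)-3a,6-diethyl-5-methyl-3a,6,7,7a-tetrahydro-2-benzofuran-1(3H)-one | CC1=C[C@]2(CC)COC(=O)[C@H]2[C@H](C(OC)OC)[C@@H]1CC | intermediate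
13 | (3aS,6S,7R,7aR)-7-(dimethoxymethyl)-3a,6-diethyl-5,7a-dimethyl-3a,6,7,7a-tetrahydro-2-benzofuran-1(3H)-one | CC1=C[C@]2(CC)COC(=O)[C@]2(C)[C@H](C(OC)OC)[C@@H]1CC | intermediate
14 | potassium (1R,2S,5S,6R)-6-(dimethoxymethyl)-2,5-diethyl-2-(hydroxymethyl)-1,4-dimethylcyclohex-3-ene-1-carboxylate | CC1=C[C@](CC)(CO)[C@](C)(C(=O)[O-])[C@H](C(OC)OC)[C@@H]1CC.[K+] | intermediate
15 | prop-2-en-1-yl (1R,2S,5S,6R)-6-(dimethoxymethyl)-2,5-diethyl-2-(hydroxymethyl)-1,4-dimethylcyclohex-3-ene-1-carboxylate | CC1=C[C@](CC)(CO)[C@](C)(C(=O)OCC=C)[C@H](C(OC)OC)[C@@H]1CC | intermediate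
16 | prop-2-en-1-yl (1R,2S,5S,6R)-6-(dimethoxymethyl)-2,5-diethyl-2-formyl-1,4-dimethylcyclohex-3-ene-1-carboxylate | CC1=C[C@](CC)(C=O)[C@](C)(C(=O)OCC=C)[C@H](C(OC)OC)[C@@H]1CC | intermediate
17 | 2-(triphenylphosphoranylidene)propanal | CC(C=O)=P(c1ccccc1)(c1ccccc1)c1ccccc1 | starting material
18 | prop-2-en-1-yl (1R,2R,5S,6R)-6-(dimethoxymethyl)-2,5-diethyl-1,4-dimethyl-2-[(1E)-2-methyl-3-oxoprop-1-en-1-yl]cyclohex-3-ene-1-carboxylate | CC1=C[C@](CC)(/C=C(C)/C=O)[C@](C)(C(=O)OCC=C)[C@H](C(OC)OC)[C@@H]1CC | intermediate
19 | diethyl benzylphosphonate | CCOP(=O)(Cc1ccccc1)OCC | starting material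
20 | prop-2-en-1-yl (1R,2S,5S,6R)-6-(dimethoxymethyl)-2,5-diethyl-1,4-dimethyl-2-[(1E,3E)-2-methyl-4-phenylbuta-1,3-dien-1-yl]cyclohex-3-ene-1-carboxylate | CC1=C[C@](CC)(/C=C(C)/C=C/c2ccccc2)[C@](C)(C(=O)OCC=C)[C@H](C(OC)OC)[C@@H]1CC | intermediate
21 | prop-2-en-1-yl (1R,2S,5S,6R)-2,5-diethyl-6-formyl-1,4-dimethyl-2-[(1E,3E)-2-methyl-4-phenylbuta-1,3-dien-1-yl]cyclohex-3-ene-1-carboxylate (formyl cis to the C3a ethyl) | CC1=C[C@](CC)(/C=C(C)/C=C/c2ccccc2)[C@](C)(C(=O)OCC=C)[C@H](C=O)[C@@H]1CC | intermediate
22 | prop-2-en-1-yl (1R,2S,5S,6S)-2,5-diethyl-6-formyl-1,4-dimethyl-2-[(1E,3E)-2-methyl-4-phenylbuta-1,3-dien-1-yl]cyclohex-3-ene-1-carboxylate (formyl trans to the C3a ethyl) | CC1=C[C@](CC)(/C=C(C)/C=C/c2ccccc2)[C@](C)(C(=O)OCC=C)[C@@H](C=O)[C@@H]1CC | intermediate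
23 | prop-2-en-1-yl (1R,2S,5S,6S)-2,5-diethyl-6-(1-hydroxypropyl)-1,4-dimethyl-2-[(1E,3E)-2-methyl-4-phenylbuta-1,3-dien-1-yl]cyclohex-3-ene-1-carboxylate (carbinol epimers) | CC1=C[C@](CC)(/C=C(C)/C=C/c2ccccc2)[C@](C)(C(=O)OCC=C)[C@@H](C(O)CC)[C@@H]1CC | intermediate
24 | prop-2-en-1-yl (1R,2S,5S,6S)-2,5-diethyl-1,4-dimethyl-2-[(1E,3E)-2-methyl-4-phenylbuta-1,3-dien-1-yl]-6-propanoylcyclohex-3-ene-1-carboxylate | CC1=C[C@](CC)(/C=C(C)/C=C/c2ccccc2)[C@](C)(C(=O)OCC=C)[C@@H](C(=O)CC)[C@@H]1CC | intermediate
25 | (trimethylsilyl)diazomethane | C[Si](C)(C)C=[N+]=[N-] | starting material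
26 | lithium alkoxide from addition of lithiated 25 to the ketone carbon of 24 (carbinol epimers) | CC1=C[C@](CC)(/C=C(C)/C=C/c2ccccc2)[C@](C)(C(=O)OCC=C)[C@@H](C([O-])(CC)C(=[N+]=[N-])[Si](C)(C)C)[C@@H]1CC.[Li+] | intermediate
27 | alkylidene carbene: 24 with the ketone oxygen replaced by a divalent carbon | CC1=C[C@](CC)(/C=C(C)/C=C/c2ccccc2)[C@](C)(C(=O)OCC=C)[C@@H](C(CC)=[C])[C@@H]1CC | intermediate
28 | prop-2-en-1-yl (3R,3aS,6S,7R,7aR)-1,6-diethyl-3,4,7-trimethyl-6-[(1E,3E)-2-methyl-4-phenylbuta-1,3-dien-1-yl]-3a,6,7,7a-tetrahydro-3H-indene-7-carboxylate | CCC1=C[C@@H](C)[C@@H]2C(C)=C[C@@](/C=C(C)/C=C/c3ccccc3)(CC)[C@](C)(C(=O)OCC=C)[C@@H]12 | intermediate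
29 | (3R,3aS,6S,7R,7aR)-1,6-diethyl-3,4,7-trimethyl-6-[(1E,3E)-2-methyl-4-phenylbuta-1,3-dien-1-yl]-3a,6,7,7a-tetrahydro-3H-indene-7-carboxylic acid | CCC1=C[C@@H](C)[C@@H]2C(C)=C[C@@](/C=C(C)/C=C/c3ccccc3)(CC)[C@](C)(C(=O)O)[C@@H]12 | target

## Step count and least certain steps

Total: 18 steps. Longest linear sequence: 18 steps, from 1 and 2 to 29.

Step 17 (key step). The likeliest failure is enolisation of the hindered ethyl ketone by the basic lithiated diazo reagent instead of addition, which would return 24. A second risk is insertion into the C7 methyl group if the ethyl group is held in an unfavourable rotamer. The fallback sets out from 24: a Wittig reaction with Ph3P=CHCl, made from (chloromethyl)triphenylphosphonium chloride and KOtBu, would give the vinyl chloride F1 as an E/Z mixture. Alpha-elimination with KN(SiMe3)2 in Et2O then generates the same carbene 27 with no enolisable carbonyl in the flask, and the route is rejoined at 28.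

Step 5. The gamma-acetal enone can lose methanol to a methoxymethylene dienone under Lewis acid, and some attack at the alpha carbon C4 is possible; both follow from the vinylogous acidity of H-7a and the oxocarbenium character of the electrophile. The fallback sets out from 8: 1,3-dithian-2-ylium tetrafluoroborate, a sulfur-stabilised cation that alkylates dienol silyl ethers at the gamma carbon, would give the dithianyl enone F2. PhI(OCOCF3)2 in methanol would then exchange the thioacetal for the dimethyl acetal and return to 9.

Step 6. O-Sulfonylation of the congested tetrasubstituted lithium enolate, flanked by quaternary C6, may be incomplete, and the copper species present can erode it further. The fallback sets out from 9: the cuprate addition is quenched with aqueous NH4Cl to give the saturated ketone F3, a mixture of C4 epimers. F3 is deprotonated with KN(SiMe3)2, which can only act at C4 because C6 is quaternary, and the potassium enolate is triflated with Comins' reagent to rejoin the route at 10.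

Step 10. The hydroxy ester 15 can close back to lactone 13 with loss of allyl alcohol, helped by the two quaternary carbons that hold hydroxyl and ester together. The fallback sets out from 13 and passes through 14 and 15 as before, but 15 is capped in the same flask with Et3SiCl and imidazole to give the triethylsilyl ether F4, which can be purified. Swern conditions ((COCl)2, DMSO, then Et3N) are known to convert primary triethylsilyl ethers directly into aldehydes, and this returns to 16 without a free hydroxyl ever being isolated.

Step 12. The aldehyde of 16 sits between two quaternary carbons, and the weakly nucleophilic formyl-stabilised ylide may react too slowly even in refluxing toluene. The fallback sets out from 16: a Horner–Wadsworth–Emmons reaction with the more nucleophilic anion of triethyl 2-phosphonopropanoate (LiCl, DBU, MeCN) would give the E-enoate F5. iBu2AlH at −78 °C should reduce this unhindered conjugated ester to the allylic alcohol F6 in preference to the neopentyl allyl ester, and MnO2 would oxidise F6 to rejoin the route at 18.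

## Further compounds

F1 | step 17 | prop-2-en-1-yl (1R,2S,5S,6S)-6-(1-chlorobut-1-en-2-yl)-2,5-diethyl-1,4-dimethyl-2-[(1E,3E)-2-methyl-4-phenylbuta-1,3-dien-1-yl]cyclohex-3-ene-1-carboxylate (E/Z mixture at the chloroalkene) | CC1=C[C@](CC)(/C=C(C)/C=C/c2ccccc2)[C@](C)(C(=O)OCC=C)[C@@H](C(CC)=CCl)[C@@H]1CC
F2 | step 5 | ethyl (1S,2R,6S)-6-{[(tert-butyldimethylsilyl)oxy]methyl}-2-(1,3-dithian-2-yl)-6-ethyl-4-methyl-5-oxocyclohex-3-ene-1-carboxylate | CC1=C[C@@H](C2SCCCS2)[C@H](C(=O)OCC)[C@@](CC)(CO[Si](C)(C)C(C)(C)C)C1=O
F3 | step 6 | ethyl (1S,2S,5S,6R)-2-{[(tert-butyldimethylsilyl)oxy]methyl}-6-(dimethoxymethyl)-2,5-diethyl-4-methyl-3-oxocyclohexane-1-carboxylate (C4 epimers) | CC1C(=O)[C@](CC)(CO[Si](C)(C)C(C)(C)C)[C@@H](C(=O)OCC)[C@H](C(OC)OC)[C@@H]1CC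
F4 | step 10 | prop-2-en-1-yl (1R,2S,5S,6R)-6-(dimethoxymethyl)-2,5-diethyl-1,4-dimethyl-2-{[(triethylsilyl)oxy]methyl}cyclohex-3-ene-1-carboxylate | CC1=C[C@](CC)(CO[Si](CC)(CC)CC)[C@](C)(C(=O)OCC=C)[C@H](C(OC)OC)[C@@H]1CC
F5 | step 12 | prop-2-en-1-yl (1R,2R,5S,6R)-6-(dimethoxymethyl)-2-[(1E)-3-ethoxy-2-methyl-3-oxoprop-1-en-1-yl]-2,5-diethyl-1,4-dimethylcyclohex-3-ene-1-carboxylate | CC1=C[C@](CC)(/C=C(C)/C(=O)OCC)[C@](C)(C(=O)OCC=C)[C@H](C(OC)OC)[C@@H]1CC
F6 | step 12 | prop-2-en-1-yl (1R,2R,5S,6R)-6-(dimethoxymethyl)-2,5-diethyl-2-[(1E)-3-hydroxy-2-methylprop-1-en-1-yl]-1,4-dimethylcyclohex-3-ene-1-carboxylate | CC1=C[C@](CC)(/C=C(C)/CO)[C@](C)(C(=O)OCC=C)[C@H](C(OC)OC)[C@@H]1CC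
A1 | alternative 1 | methyl 1-[(tert-butyldimethylsilyl)oxy]-6-ethyl-3,7-dimethyl-4-oxo-2,3,3a,4,7,7a-hexahydro-1H-indene-7-carboxylate (target numbering, configuration as drawn) | CCC1=CC(=O)[C@H]2[C@H](C)C[C@@H](O[Si](C)(C)C(C)(C)C)[C@@H]2[C@@]1(C)C(=O)OC
A2 | alternative 2 | 6-(but-1-en-2-yl)-5-(but-3-en-2-yl)-2-{[(tert-butyldimethylsilyl)oxy]methyl}-2-ethyl-1,4-dimethylcyclohex-3-ene-1-carboxylic acid (configuration as drawn) | C=C[C@@H](C)[C@@H]1C(C)=C[C@@](CO[Si](C)(C)C(C)(C)C)(CC)[C@](C)(C(=O)O)[C@H]1C(=C)CC
A3 | alternative 3 | 2-(trimethylsilyl)ethyl 6-{[(tert-butyldimethylsilyl)oxy]methyl}-6-ethyl-3,4,7-trimethyl-1-oxo-2,3,3a,6,7,7a-hexahydro-1H-indene-7-carboxylate (target numbering, configuration as drawn) | O=C1C[C@@H](C)[C@@H]2C(C)=C[C@@](CO[Si](C)(C)C(C)(C)C)(CC)[C@](C)(C(=O)OCC[Si](C)(C)C)[C@@H]12
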